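**Retrosynthetic overview**
- The free 4'-OH is unmasked last. Hydrogenolysis of a C2-symmetric p-xylylene-bridged bis-flavanone gives two molecules of target, so the bridge serves as the phenol protection.
- The two C4 ketones come from C4–H oxidation of the corresponding bis(4-methoxyflavan).
- Key disconnection: O1–C2 and C3–C4 in both halves at once. This is a double catalytic asymmetric oxa-[4+2] of two α-methoxy o-quinone methides (A ring) with a bis-styrene (two B rings).
- The bis-styrene comes from 4-vinylguaiacol and 1,4-bis(bromomethyl)benzene. The quinone methide precursor comes from ortho-formylation of 3,4,5-trimethoxyphenol.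
- Ring order: all aromatic rings are bought. The two pyran rings are the only rings built, and they form together in step 3.

The route is written for the N-triflylphosphoramide enantiomer that gives the 2S series. The sense is checked by CD on the bis-flavanone, and both catalyst enantiomers are commercial.

**Step 1**
Reactants: 1 2-methoxy-4-vinylphenol (2.05 equiv); 2 1,4-bis(bromomethyl)benzene
Product: 3 1,4-bis[(2-methoxy-4-vinylphenoxy)methyl]benzene
Conditions: K2CO3, DMF, 40 °C (trace BHT)
Reagents that add atoms: none
Why: Williamson ether synthesis, in which the guaiacol phenoxide displaces both primary benzylic bromides (SN2) and the bridge protects two B-ring phenols at once; no stereocentre.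

**Step 2**
Reactants: 4 3,4,5-trimethoxyphenol
Product: 5 2-hydroxy-4,5,6-trimethoxybenzaldehyde
Conditions: MgCl2, Et3N, (CH2O)n, MeCN, reflux; 1 M HCl work-up
Reagents that add atoms: formaldehyde (as paraformaldehyde), C=O
Why: Casnati–Skattebøl ortho-formylation, in which the magnesium phenoxide delivers formaldehyde only to the two equivalent ortho positions and a second formaldehyde takes up hydride (Oppenauer type) to give the salicylaldehyde; no stereocentre.

**Step 3 (key step)**
Reactants: 3 1,4-bis[(2-methoxy-4-vinylphenoxy)methyl]benzene; 5 2-hydroxy-4,5,6-trimethoxybenzaldehyde (2.3 equiv)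
Product: 8 1,4-bis({4-[(2S,4S)-4,5,6,7-tetramethoxychroman-2-yl]-2-methoxyphenoxy}methyl)benzene, via salicylaldehyde dimethyl acetal 6 (not isolated), via alpha-methoxy o-quinone methide 7 (not isolated)
Conditions: HC(OMe)3 (3 equiv), 3,3'-bis(2,4,6-triisopropylphenyl)-BINOL N-triflylphosphoramide (10 mol %, the enantiomer that gives the 2S configuration), 5 Å MS, toluene, rt then −30 °C
Reagents that add atoms: trimethyl orthoformate, COC(OC)OC
Why: Proposed new method: acid-catalysed acetalisation of 5 and loss of methanol give the push–pull quinone methide 7 (or its O-protonated oxocarbenium form) bound to the chiral phosphoramide anion, each electron-rich 4-alkoxystyrene end of 3 then attacks C4 through its CH2 carbon while the benzylic carbon is captured by the quinone methide oxygen (inverse-electron-demand oxa-Diels–Alder, endo, mainly 2,4-cis), so both pyran rings and both C2 centres (S, catalyst control) form in one operation and a wrong-sense event ends up in a separable meso isomer (95:5 per event gives about 99% ee for the C2-symmetric product); the closest known reaction types are the Lewis-acid three-component salicylaldehyde/orthoformate/styrene chroman synthesis, chiral N-triflylphosphoramide-catalysed o-quinone methide/styrene [4+2] cycloadditions, and the confined-acid intramolecular [4+2] of α-alkoxy o-quinone methides made from salicylaldehydes.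

**Step 4**
Reactants: 8 1,4-bis({4-[(2S,4S)-4,5,6,7-tetramethoxychroman-2-yl]-2-methoxyphenoxy}methyl)benzene
Product: 9 1,4-bis({4-[(2S)-5,6,7-trimethoxy-4-oxochroman-2-yl]-2-methoxyphenoxy}methyl)benzene
Conditions: DDQ (2.5 equiv), CH2Cl2–H2O 18:1, 0 °C to rt; meso isomer removed by chromatography/recrystallisation
Reagents that add atoms: water, O
Why: DDQ oxidation of a benzylic ether by hydride abstraction, selective for C4–H because that cation is an oxocarbenium ion conjugated with the ortho/para-oxygenated A ring (the same C4 selectivity as in DDQ functionalisation of protected flavan-3-ols); water gives a hemiketal that loses methanol to the deactivated aryl ketone, C2 is untouched, and the C4 centre is erased.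

**Step 5**
Reactants: 9 1,4-bis({4-[(2S)-5,6,7-trimethoxy-4-oxochroman-2-yl]-2-methoxyphenoxy}methyl)benzene
Product: 10 agecorynin E, (2S)-2-(4-hydroxy-3-methoxyphenyl)-5,6,7-trimethoxychroman-4-one (2 mol per mol of 9)
Conditions: H2 (1 atm), 10% Pd/C, EtOAc–THF, rt
Reagents that add atoms: none
Why: Catalytic hydrogenolysis of both benzyl-type aryl ether C–O bonds under neutral conditions, which avoids the base-induced retro-oxa-Michael (chalcone/quinone methide) racemisation of a 4'-hydroxyflavanone; C2 stays S.

**Compound list**
1 | 2-methoxy-4-vinylphenol | COc1cc(C=C)ccc1O | starting material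
2 | 1,4-bis(bromomethyl)benzene | BrCc1ccc(CBr)cc1 | starting material
3 | 1,4-bis[(2-methoxy-4-vinylphenoxy)methyl]benzene | COc1cc(C=C)ccc1OCc1ccc(COc2ccc(C=C)cc2OC)cc1 | intermediate
4 | 3,4,5-trimethoxyphenol | COc1cc(O)cc(OC)c1OC | starting material
5 | 2-hydroxy-4,5,6-trimethoxybenzaldehyde | COc1cc(O)c(C=O)c(OC)c1OC | intermediate
6 | 2-(dimethoxymethyl)-3,4,5-trimethoxyphenol | COc1cc(O)c(C(OC)OC)c(OC)c1OC | intermediate
7 | 3,4,5-trimethoxy-6-(methoxymethylidene)cyclohexa-2,4-dien-1-one | COC=C1C(=O)C=C(OC)C(OC)=C1OC | intermediate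
8 | 1,4-bis({4-[(2S,4S)-4,5,6,7-tetramethoxychroman-2-yl]-2-methoxyphenoxy}methyl)benzene | COc1cc([C@@H]2C[C@H](OC)c3c(cc(OC)c(OC)c3OC)O2)ccc1OCc1ccc(COc2ccc([C@@H]3C[C@H](OC)c4c(cc(OC)c(OC)c4OC)O3)cc2OC)cc1 | intermediate
9 | 1,4-bis({4-[(2S)-5,6,7-trimethoxy-4-oxochroman-2-yl]-2-methoxyphenoxy}methyl)benzene | COc1cc([C@@H]2CC(=O)c3c(cc(OC)c(OC)c3OC)O2)ccc1OCc1ccc(COc2ccc([C@@H]3CC(=O)c4c(cc(OC)c(OC)c4OC)O3)cc2OC)cc1 | intermediate
10 | agecorynin E, (2S)-2-(4-hydroxy-3-methoxyphenyl)-5,6,7-trimethoxychroman-4-one | COc1cc([C@@H]2CC(=O)c3c(cc(OC)c(OC)c3OC)O2)ccc1O | target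

**Total steps:** 5. **Longest linear sequence:** 4 (4 → 5 → 8 → 9 → 10, or 1 → 3 → 8 → 9 → 10).

**Steps most likely to fail**

**Step 3.** The risks are cationic oligomerisation of the styrene ends, a sluggish quinone methide, and low enantioselectivity.

The fallback sets out from 4 and comes back at 10. It sets the stereocentre by C–C bond formation on a preformed ring.
- 4 is acetylated (AcOH, BF3·OEt2) to 1-(2-hydroxy-4,5,6-trimethoxyphenyl)ethanone F1.
- F1 is condensed with DMF dimethyl acetal to (E)-3-(dimethylamino)-1-(2-hydroxy-4,5,6-trimethoxyphenyl)prop-2-en-1-one F2.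
- F2 is closed with aqueous HCl to 5,6,7-trimethoxychromone F3.
- F3 is arylated with commercial [4-(benzyloxy)-3-methoxyphenyl]boronic acid by Pd(II)/t-BuPyOx (or Rh/chiral diene) asymmetric conjugate addition. This gives (2S)-2-[4-(benzyloxy)-3-methoxyphenyl]-5,6,7-trimethoxychroman-4-one F4.
- Hydrogenolysis of F4 gives 10.

**Step 4.** The risks are competing hydride abstraction at C2–H and over-oxidation through the 4-methoxyflav-3-ene to the flavone.

The fallback sets out from 8 and comes back at 9. It replaces C–H oxidation by ionisation followed by alcohol oxidation. The labile C4–OMe groups are solvolysed (PPTS, aqueous acetone) to the C4-epimeric bis(flavan-4-ol) 1,4-bis({4-[(2S)-4-hydroxy-5,6,7-trimethoxychroman-2-yl]-2-methoxyphenoxy}methyl)benzene F5. F5 is then oxidised with Dess–Martin periodinane to 9.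

**Step 5.** The risks are reduction of the aryl ketone and hydrogenolysis of the benzylic C2–O1 bond.

The fallback sets out from 9 and comes back at 10. It uses acidolytic benzyl transfer instead of reduction. TFA with excess pentamethylbenzene at rt moves the xylylene unit onto the arene scavenger by Friedel–Crafts capture. BCl3-type reagents are avoided because they would cleave the 5-OMe group next to the carbonyl. No new route compound is made.

**Further compounds**
F1 | step 3 | 1-(2-hydroxy-4,5,6-trimethoxyphenyl)ethanone | CC(=O)c1c(O)cc(OC)c(OC)c1OC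
F2 | step 3 | (E)-3-(dimethylamino)-1-(2-hydroxy-4,5,6-trimethoxyphenyl)prop-2-en-1-one | CN(C)/C=C/C(=O)c1c(O)cc(OC)c(OC)c1OC
F3 | step 3 | 5,6,7-trimethoxychromone | COc1cc2occc(=O)c2c(OC)c1OC
F4 | step 3 | (2S)-2-[4-(benzyloxy)-3-methoxyphenyl]-5,6,7-trimethoxychroman-4-one | COc1cc([C@@H]2CC(=O)c3c(cc(OC)c(OC)c3OC)O2)ccc1OCc1ccccc1
F5 | step 4 | 1,4-bis({4-[(2S)-4-hydroxy-5,6,7-trimethoxychroman-2-yl]-2-methoxyphenoxy}methyl)benzene (C4 epimers) | COc1cc([C@@H]2CC(O)c3c(cc(OC)c(OC)c3OC)O2)ccc1OCc1ccc(COc2ccc([C@@H]3CC(O)c4c(cc(OC)c(OC)c4OC)O3)cc2OC)cc1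
F0 | step 5 | none | none
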